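**Retrosynthetic overview**
1. The oxolane bridge closes last: the C6 hydroxyl adds to the ring A enone (oxa-Michael, sets C3). The acrylic acid comes from a C13 acetyl group (enol triflate, then hydroxycarbonylation).
2. The δ-lactone and ring C form in one flask from aldehyde 10: hydride reduction, acyl transfer of the alkoxide to the activated acrylate ester, then an enamine 6-endo Michael addition (C13–C14 bond; sets C8 and C13).
3. The C9–C10 bond comes from an amine-catalysed SN2′ allylation of formyl ketone 9 with Morita–Baylis–Hillman carbonate 5 (sets quaternary C10 and C9).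
4. 9 comes from 4,4-dimethylcyclohexa-2,5-dienone by desymmetrising conjugate addition (sets C5) and formylation; 5 comes from 5-oxohexanal and 2,2,2-trifluoroethyl acrylate.
5. Ring order: ring A (from the starting enone) → lactone + ring C (one operation) → oxolane bridge.

Assumption: locants C1–C20 follow ent-kaurane numbering of the target (C10 spiro carbon; C7 lactone carbonyl; C20 lactone CH2; C6 ether CH2; C13 carries the acrylic acid; C14 is the ring C CH2 next to C8); the carbinol centre of 4 and 5 is racemic and is erased in step 6.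

**Step 1**
Reactants: 1 1-methylcyclopentene
Product: 2 5-oxohexanal
Conditions: O3, CH2Cl2, −78 °C; then Me2S, −78 → 23 °C
Reagents that add atoms: ozone, [O-][O+]=O
Why: Ozonolysis with reductive work-up cleaves the ring alkene to the keto aldehyde; no stereocentre is formed.

**Step 2**
Reactants: 2 5-oxohexanal; 3 2,2,2-trifluoroethyl acrylate
Product: 4 2,2,2-trifluoroethyl 3-hydroxy-2-methylidene-7-oxooctanoate (racemic)
Conditions: 1,4-diazabicyclo[2.2.2]octane (0.5 equiv), neat, 23 °C
Reagents that add atoms: none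
Why: Morita–Baylis–Hillman reaction in which only the aldehyde reacts (the ketone is inert) and the activated trifluoroethyl acrylate keeps the reaction fast; the new carbinol centre is racemic and is destroyed in step 6.

**Step 3**
Reactants: 4 2,2,2-trifluoroethyl 3-hydroxy-2-methylidene-7-oxooctanoate
Product: 5 2,2,2-trifluoroethyl 3-[(tert-butoxycarbonyl)oxy]-2-methylidene-7-oxooctanoate (racemic)
Conditions: Boc2O, 4-(dimethylamino)pyridine (10 mol %), CH2Cl2, 0 → 23 °C
Reagents that add atoms: di-tert-butyl dicarbonate, CC(C)(C)OC(=O)OC(=O)OC(C)(C)C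
Why: Acylation of the allylic alcohol gives the carbonate leaving group, which later releases CO2 and tert-butoxide as the internal base.

**Step 4**
Reactants: 6 4,4-dimethylcyclohex-2-en-1-one
Product: 7 4,4-dimethylcyclohexa-2,5-dien-1-one
Conditions: 2,3-dichloro-5,6-dicyano-1,4-benzoquinone (DDQ), dioxane, reflux
Reagents that add atoms: none
Why: DDQ dehydrogenation of the enone (hydride abstraction from the dienol) gives the prochiral cross-conjugated dienone; no stereocentre.

**Step 5**
Reactants: 7 4,4-dimethylcyclohexa-2,5-dien-1-one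
Product: 9 (6S)-6-[(benzyloxy)methyl]-5,5-dimethyl-2-oxocyclohex-3-ene-1-carbaldehyde (hydroxymethylene enol), via magnesium dienolate 8 (not isolated)
Conditions: BnOCH2MgCl (from BnOCH2Cl, Mg, THF, −20 °C), CuBr·SMe2 (5 mol %), 1-[2-(diphenylphosphino)ferrocenyl]ethyldicyclohexylphosphine (Josiphos, 6 mol %), t-BuOMe, −78 °C; then HCO2CH2CF3, −78 → 0 °C; aq. NH4Cl
Reagents that add atoms: benzyloxymethylmagnesium chloride, Cl[Mg]COCc1ccccc1 (made in the flask from benzyl chloromethyl ether, ClCOCc1ccccc1, and Mg); 2,2,2-trifluoroethyl formate, O=COCC(F)(F)F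
Why: Copper-catalysed asymmetric conjugate addition of a Grignard reagent (Feringa-type desymmetrisation of the dienone) sets C5 under ligand control, the ligand enantiomer being the one that gives 5S, and the regiodefined magnesium enolate is C-formylated by the formate (Claisen-type acylation).

**Step 6**
Reactants: 9 (6S)-6-[(benzyloxy)methyl]-5,5-dimethyl-2-oxocyclohex-3-ene-1-carbaldehyde; 5 2,2,2-trifluoroethyl 3-[(tert-butoxycarbonyl)oxy]-2-methylidene-7-oxooctanoate
Product: 10 2,2,2-trifluoroethyl (3S)-3-[(1S,6R)-6-[(benzyloxy)methyl]-1-formyl-5,5-dimethyl-2-oxocyclohex-3-en-1-yl]-2-methylidene-7-oxooctanoate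
Conditions: hydroquinidine (anthraquinone-1,4-diyl) diether (10 mol %), toluene, 40 °C
Reagents that add atoms: none
Why: Lewis-base-catalysed allylic alkylation of a Morita–Baylis–Hillman carbonate (SN2′–SN2′) joins the enolate carbon of 9 to the γ-carbon of the allylammonium ion; C10 is set by attack anti to the pseudoaxial C5 CH2OBn group (CHO ends cis to it), and C9 is set by the chiral amine.

**Step 7**
Reactants: 10 2,2,2-trifluoroethyl (3S)-3-[(1S,6R)-6-[(benzyloxy)methyl]-1-formyl-5,5-dimethyl-2-oxocyclohex-3-en-1-yl]-2-methylidene-7-oxooctanoate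
Product: 13 (5R,8S,9R,10S,13R)-tricyclic keto lactone (cis-fused δ-lactone/ring C; C13 acetyl; C6 benzyl ether; ring A enone), via hydroxy ester 11 (not isolated), via methylene lactone 12 (not isolated)
Conditions: LiAlH(OtBu)3 (1.1 equiv), THF, −78 → 0 °C; then AcOH (2 equiv), pyrrolidine (30 mol %), 40 °C
Reagents that add atoms: none
Why: Chemoselective hydride reduction of the non-enolisable aldehyde, acyl transfer of the alkoxide to the activated ester (spiro α-methylene δ-lactone) and an enamine-mediated intramolecular 6-endo Michael addition close the lactone and ring C in one flask; the epimerisable C13 acetyl settles equatorial (trans to the equatorial C10 on the new chair), and the lactone enolate at C8 is protonated from the less hindered equatorial direction, on the side of H9 and away from spiro ring A (Zimmerman-type kinetic protonation of an exocyclic enolate), which puts C7 axial and gives the cis ring fusion.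

**Step 8**
Reactants: 13 (5R,8S,9R,10S,13R)-tricyclic keto lactone
Product: 14 C16 enol triflate of 13 (1-substituted vinyl trifluoromethanesulfonate at C13)
Conditions: KN(SiMe3)2 (1.1 equiv), THF, −78 °C; then PhNTf2, −78 → 0 °C
Reagents that add atoms: N-phenylbis(trifluoromethanesulfonimide), O=S(=O)(N(c1ccccc1)S(=O)(=O)C(F)(F)F)C(F)(F)F
Why: Kinetic deprotonation of the methyl ketone at CH3 and O-triflation give the terminal vinyl triflate; the ring A ketone cannot enolise (quaternary C10 on one side, vinylic carbon on the other), and no stereocentre is touched.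

**Step 9**
Reactants: 14 C16 enol triflate of 13
Product: 15 (5R,8S,9R,10S,13R)-2-substituted acrylic acid (C6 benzyl ether; ring A enone)
Conditions: Pd(OAc)2 (5 mol %), 1,3-bis(diphenylphosphino)propane (10 mol %), KOAc, CO (1 atm), DMF, 60 °C; aqueous acidic work-up
Reagents that add atoms: carbon monoxide, [C-]#[O+]; water, O
Why: Palladium-catalysed hydroxycarbonylation of a vinyl triflate (Cacchi conditions, via the acyl palladium and mixed anhydride) gives the α-substituted acrylic acid directly; no stereocentre is involved.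

**Step 10**
Reactants: 15 (5R,8S,9R,10S,13R)-2-substituted acrylic acid (C6 benzyl ether)
Product: 17 target CNP0268721.2 (3R,5R,8S,9R,10S,13R), via hydroxymethyl enone 16 (not isolated)
Conditions: BCl3, pentamethylbenzene, CH2Cl2, −78 °C; MeOH; then Et3N, CH2Cl2, 23 °C
Reagents that add atoms: none
Why: Lewis-acid debenzylation with a cation scavenger frees the C6 alcohol, which closes the oxolane by intramolecular oxa-Michael addition to the enone; the one-carbon tether can reach C3 only from its own face, which fixes C3.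

**Compound list**
1 | 1-methylcyclopentene | CC1=CCCC1 | starting material
2 | 5-oxohexanal | CC(=O)CCCC=O | intermediate
3 | 2,2,2-trifluoroethyl acrylate | C=CC(=O)OCC(F)(F)F | starting material
4 | 2,2,2-trifluoroethyl 3-hydroxy-2-methylidene-7-oxooctanoate (racemic) | CC(=O)CCCC(O)C(=C)C(=O)OCC(F)(F)F | intermediate
5 | 2,2,2-trifluoroethyl 3-[(tert-butoxycarbonyl)oxy]-2-methylidene-7-oxooctanoate (racemic) | CC(=O)CCCC(OC(=O)OC(C)(C)C)C(=C)C(=O)OCC(F)(F)F | intermediate
6 | 4,4-dimethylcyclohex-2-en-1-one | CC1(C)CCC(=O)C=C1 | starting material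
7 | 4,4-dimethylcyclohexa-2,5-dien-1-one | CC1(C)C=CC(=O)C=C1 | intermediate
8 | chloromagnesium dienolate of (5S)-5-[(benzyloxy)methyl]-4,4-dimethylcyclohex-2-en-1-one | Cl[Mg]OC1=C[C@H](COCc2ccccc2)C(C)(C)C=C1 | intermediate (not isolated)
9 | (6S)-6-[(benzyloxy)methyl]-5,5-dimethyl-2-oxocyclohex-3-ene-1-carbaldehyde (drawn as keto aldehyde; exists as the hydroxymethylene enol, C1 not defined) | O=CC1C(=O)C=CC(C)(C)[C@H]1COCc1ccccc1 | intermediate
10 | 2,2,2-trifluoroethyl (3S)-3-[(1S,6R)-6-[(benzyloxy)methyl]-1-formyl-5,5-dimethyl-2-oxocyclohex-3-en-1-yl]-2-methylidene-7-oxooctanoate | CC(=O)CCC[C@H](C(=C)C(=O)OCC(F)(F)F)[C@]1(C=O)C(=O)C=CC(C)(C)[C@H]1COCc1ccccc1 | intermediate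
11 | 2,2,2-trifluoroethyl (3S)-3-[(1S,6R)-6-[(benzyloxy)methyl]-1-(hydroxymethyl)-5,5-dimethyl-2-oxocyclohex-3-en-1-yl]-2-methylidene-7-oxooctanoate (formed as its aluminate) | CC(=O)CCC[C@H](C(=C)C(=O)OCC(F)(F)F)[C@]1(CO)C(=O)C=CC(C)(C)[C@H]1COCc1ccccc1 | intermediate (not isolated)
12 | (5S,6S,11R)-11-[(benzyloxy)methyl]-10,10-dimethyl-4-methylidene-5-(4-oxopentyl)-2-oxaspiro[5.5]undec-8-ene-3,7-dione | CC(=O)CCC[C@@H]1C(=C)C(=O)OC[C@]12C(=O)C=CC(C)(C)[C@H]2COCc1ccccc1 | intermediate (not isolated)
13 | (5R,8S,9R,10S,13R)-tricyclic keto lactone: cis-fused δ-lactone/cyclohexane with equatorial C13 acetyl, spiro at C10 to the 5-[(benzyloxy)methyl]-4,4-dimethylcyclohex-2-enone ring | CC(=O)[C@@H]1CC[C@@H]2[C@H](C1)C(=O)OC[C@]21C(=O)C=CC(C)(C)[C@H]1COCc1ccccc1 | intermediate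
14 | enol triflate of 13 (C13 bears C(=CH2)OSO2CF3) | C=C(OS(=O)(=O)C(F)(F)F)[C@@H]1CC[C@@H]2[C@H](C1)C(=O)OC[C@]21C(=O)C=CC(C)(C)[C@H]1COCc1ccccc1 | intermediate
15 | (5R,8S,9R,10S,13R)-acrylic acid with C6 benzyl ether and ring A enone | C=C(C(=O)O)[C@@H]1CC[C@@H]2[C@H](C1)C(=O)OC[C@]21C(=O)C=CC(C)(C)[C@H]1COCc1ccccc1 | intermediate
16 | C6 hydroxymethyl enone acid (debenzylated 15) | C=C(C(=O)O)[C@@H]1CC[C@@H]2[C@H](C1)C(=O)OC[C@]21C(=O)C=CC(C)(C)[C@H]1CO | intermediate (not isolated)
17 | CNP0268721.2 (3R,5R,8S,9R,10S,13R) | C=C(C(=O)O)[C@@H]1CC[C@@H]2[C@H](C1)C(=O)OC[C@]21C(=O)C[C@H]2OC[C@@H]1C2(C)C | target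

**Step count and risks**
Total steps: 10. Longest linear sequence: 8 (steps 1, 2, 3, 6, 7, 8, 9 and 10, from 1); steps 4 and 5 are a two-step side branch from 6 that joins at step 6.

Most likely to fail:

- **Step 5 (enantioselective transfer of an alkoxymethyl Grignard reagent).** α-Alkoxy Grignard reagents are untested in this copper/ferrocenylphosphine system, and the β-carbon is neopentyl. The fallback sets out from 7 and returns at 9. A rhodium-catalysed asymmetric 1,4-addition of potassium vinyltrifluoroborate (Rh(acac)(C2H4)2, BINAP enantiomer chosen for 5R, dioxane/H2O) gives (5R)-4,4-dimethyl-5-vinylcyclohex-2-en-1-one F1. Selective ozonolysis of the vinyl group (O3; Me2S) gives (1S)-2,2-dimethyl-5-oxocyclohex-3-ene-1-carbaldehyde F2. Reductive etherification (BnOSiMe3, Et3SiH, Me3SiOTf) gives (5S)-5-[(benzyloxy)methyl]-4,4-dimethylcyclohex-2-en-1-one F3, and Claisen formylation (NaH, ethyl formate) gives 9.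

- **Step 6 (C- versus O-allylation and the configuration at C9).** The catalyst may be mismatched with the C5 centre, or the hydroxymethylene oxygen may be allylated instead. The fallback sets out from 4 and 9 and returns at 10, and makes O-allylation productive. PBr3 converts 4 into the rearranged bromide 2,2,2-trifluoroethyl (2Z)-2-(bromomethyl)-7-oxooct-2-enoate F4. O-alkylation of 9 (Ag2O, CH2Cl2) gives the alkoxymethylene ketone 2,2,2-trifluoroethyl (2E)-2-({[(E)-[(6R)-6-[(benzyloxy)methyl]-5,5-dimethyl-2-oxocyclohex-3-en-1-ylidene]methyl]oxy}methyl)-7-oxooct-2-enoate F5. A thermal Claisen rearrangement (toluene, 110 °C) then forms the C9–C10 bond, the acrylate and the aldehyde of 10. In the chair transition state the allyl unit adds to the ring face anti to the C5 substituent, and the two alkene geometries of F5 translate into the required C9/C10 relationship.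

- **Step 7 (one-flask lactonisation/Michael cascade).** Possible failures are oxa-Michael addition of the alkoxide instead of acylation, retro-aldol loss of formaldehyde from the β-alkoxy ketone, isomerisation of the α-methylene lactone, aldol or Claisen side reactions of the ketone, and the wrong C8 epimer. The fallback sets out from 10 and returns at 13, and works stepwise under non-basic conditions. Reduction with NaBH4 (EtOH/CH2Cl2, −78 °C) and lactonisation with 4-(dimethylamino)pyridine allow 12 to be isolated. The thermodynamic enol ether (Me3SiCl, NaI, Et3N, MeCN) is the trimethylsilyl enol ether of 12 F6. An intramolecular Mukaiyama–Michael addition promoted by TiCl4 (CH2Cl2, −78 °C) with a cold aqueous quench (kinetic protonation at C8) gives 13.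

**Further compounds**
F1 | step 5 | (5R)-4,4-dimethyl-5-vinylcyclohex-2-en-1-one | C=C[C@H]1CC(=O)C=CC1(C)C
F2 | step 5 | (1S)-2,2-dimethyl-5-oxocyclohex-3-ene-1-carbaldehyde | O=C[C@H]1CC(=O)C=CC1(C)C
F3 | step 5 | (5S)-5-[(benzyloxy)methyl]-4,4-dimethylcyclohex-2-en-1-one | O=C1C[C@H](COCc2ccccc2)C(C)(C)C=C1
F4 | step 6 | 2,2,2-trifluoroethyl (2Z)-2-(bromomethyl)-7-oxooct-2-enoate | CC(=O)CCC/C=C(\CBr)C(=O)OCC(F)(F)F
F5 | step 6 | 2,2,2-trifluoroethyl (2E)-2-({[(E)-[(6R)-6-[(benzyloxy)methyl]-5,5-dimethyl-2-oxocyclohex-3-en-1-ylidene]methyl]oxy}methyl)-7-oxooct-2-enoate | CC(=O)CCC/C=C(\CO/C=C1/C(=O)C=CC(C)(C)[C@H]1COCc1ccccc1)C(=O)OCC(F)(F)F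
F6 | step 7 | trimethylsilyl enol ether of 12 ((Z)-4-(trimethylsilyloxy)pent-3-enyl side chain) | C/C(O[Si](C)(C)C)=C/CC[C@@H]1C(=C)C(=O)OC[C@]12C(=O)C=CC(C)(C)[C@H]2COCc1ccccc1
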